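**Plan**

1. Retrosynthesis: the two MOM ethers and the C4 carbonyl (masked as a 1,3-dithiane) are unveiled last; ring C is then cut at C3–C4 and at O1–C8a, which leaves a ring A acyl-anion equivalent and a ring B aryl oxirane.
2. Enabling feature: C4 is an aryl carbonyl carbon whose polarity can be inverted as a 2-aryl-1,3-dithiane carbanion; O1–C2–C3 is exactly an oxirane; C8a sits ortho to C4a and meta to both ring A oxygens (C5, C7), so a fluorine there can be displaced by the tethered C2 alkoxide.
3. Forward: ring B fragment by double prenylation of a dibromoanisate, chloromethyl ketone formation, asymmetric transfer hydrogenation and oxirane closure; ring A fragment by formylation of 5-fluororesorcinol, dithiane formation and MOM protection.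
4. Ring C is then closed in one pot onto the finished rings A and B, followed by dithiane hydrolysis and MOM cleavage under non-basic conditions.
5. Stereochemistry: C2 is set by catalyst-controlled transfer hydrogenation and carried through the (R)-oxirane; its C2–O bond is never broken, so the (R)-oxirane gives the (2S)-flavanone (the descriptor changes, the geometry does not).

Key step: step 8

Remark: 5-fluororesorcinol, methyl 3,5-dibromo-4-hydroxybenzoate and tributyl(prenyl)stannane are assumed to be catalogue compounds; positions are given in flavanone numbering (O1, C2, C3, C4, C4a, C5 to C8, C8a; rings A, B, C).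

**Route**

Step 1
Reactants: 1 methyl 3,5-dibromo-4-hydroxybenzoate; 2 iodomethane
Product: 3 methyl 3,5-dibromo-4-methoxybenzoate
Conditions: MeI, K2CO3, acetone, reflux
Reagents that add atoms: iodomethane, CI
Why: Williamson O-methylation of the acidic 2,6-dibromophenol should be clean, since the phenoxide is the only nucleophile present.

Step 2
Reactants: 3 methyl 3,5-dibromo-4-methoxybenzoate; 4 tributyl(3-methylbut-2-en-1-yl)stannane
Product: 5 methyl 4-methoxy-3,5-bis(3-methylbut-2-en-1-yl)benzoate
Conditions: Pd(PPh3)4 (cat.), DMF, 100 °C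
Reagents that add atoms: tributyl(3-methylbut-2-en-1-yl)stannane, CCCC[Sn](CCCC)(CCCC)CC=C(C)C
Why: Double Stille cross-coupling (oxidative addition of zerovalent palladium into each ester-activated C–Br bond, transmetalation, reductive elimination from the less hindered primary σ-allyl complex) should place a linear prenyl group at both positions.

Step 3
Reactants: 5 methyl 4-methoxy-3,5-bis(3-methylbut-2-en-1-yl)benzoate; 6 chloroiodomethane
Product: 8 2-chloro-1-[4-methoxy-3,5-bis(3-methylbut-2-en-1-yl)phenyl]ethan-1-one, via lithium hemiketal 7 (not isolated)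
Conditions: ICH2Cl, MeLi·LiBr, THF, −78 °C; then sat. aq. NH4Cl
Reagents that add atoms: chloroiodomethane, ClCI
Why: Chloromethyllithium, made by I/Li exchange in the presence of the ester, adds once to the carbonyl, and hemiketal 7 persists at −78 °C so that it collapses to the chloromethyl ketone only on quench (carbenoid acylation of an ester to an α-chloro ketone).

Step 4
Reactants: 8 2-chloro-1-[4-methoxy-3,5-bis(3-methylbut-2-en-1-yl)phenyl]ethan-1-one
Product: 10 (2R)-2-[4-methoxy-3,5-bis(3-methylbut-2-en-1-yl)phenyl]oxirane, via chlorohydrin 9 (not isolated)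
Conditions: RuCl[(S,S)-TsDPEN](p-cymene) (cat.), HCO2H/Et3N 5:2, EtOAc, rt; then aq. NaOH, i-PrOH, 0 °C to rt; filtration through Et3N-deactivated SiO2
Reagents that add atoms: none
Why: Noyori asymmetric transfer hydrogenation reduces only the C=O and sets the carbinol center under catalyst control (the (S,S) ligand is expected to deliver hydride to the same face as in acetophenone to (S)-1-phenylethanol, which here is the (R)-chlorohydrin because CH2Cl outranks aryl; the (R,R) complex is used if the sense proves opposite), and hydroxide then closes the oxirane by intramolecular Williamson displacement without touching that center.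

Step 5
Reactants: 11 5-fluorobenzene-1,3-diol; 12 N,N-dimethylformamide; 13 water
Product: 15 2-fluoro-4,6-dihydroxybenzaldehyde, via aryl iminium chloride 14 (not isolated)
Conditions: POCl3, DMF, MeCN, 0 °C to rt; then H2O, 50 °C
Reagents that add atoms: N,N-dimethylformamide, CN(C)C=O; water, O
Why: Vilsmeier–Haack formylation should attack the carbon para to one hydroxyl and ortho to the other (the orcinol pattern), which is the carbon next to fluorine, and hydrolysis of iminium salt 14 releases the aldehyde.

Step 6
Reactants: 15 2-fluoro-4,6-dihydroxybenzaldehyde; 16 propane-1,3-dithiol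
Product: 17 2-(2-fluoro-4,6-dihydroxyphenyl)-1,3-dithiane
Conditions: HS(CH2)3SH, BF3·OEt2, THF/CH2Cl2, 0 °C to rt
Reagents that add atoms: propane-1,3-dithiol, SCCCS
Why: Lewis-acid-catalyzed dithioacetalization masks C4 as the acyl-anion precursor, and it is run before MOM protection because BF3 with a thiol would cleave MOM ethers.

Step 7
Reactants: 17 2-(2-fluoro-4,6-dihydroxyphenyl)-1,3-dithiane; 18 chloromethyl methyl ether
Product: 19 2-[2-fluoro-4,6-bis(methoxymethoxy)phenyl]-1,3-dithiane
Conditions: MOMCl, i-Pr2NEt, CH2Cl2, 0 °C to rt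
Reagents that add atoms: chloromethyl methyl ether, COCCl
Why: Williamson-type O-alkylation of both phenols gives MOM ethers that tolerate n-BuLi and hot alkoxide and leave later under mild acid.

Step 8
Reactants: 19 2-[2-fluoro-4,6-bis(methoxymethoxy)phenyl]-1,3-dithiane; 10 (2R)-2-[4-methoxy-3,5-bis(3-methylbut-2-en-1-yl)phenyl]oxirane
Product: 22 (2S)-5,7-bis(methoxymethoxy)-2-[4-methoxy-3,5-bis(3-methylbut-2-en-1-yl)phenyl]-2,3-dihydrospiro[chromene-4,2'-[1,3]dithiane], via lithiated dithiane 20 (not isolated), via lithium alkoxide 21 (not isolated)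
Conditions: n-BuLi, THF, −78 °C; 10, DMPU, −78 °C to rt; then 65 °C
Reagents that add atoms: none
Why: Proposed new method: n-BuLi removes the doubly sulfur-stabilized benzylic C–H of dithiane 19 to give carbanion 20, which opens oxirane 10 by SN2 attack at its unsubstituted CH2 (forming C3–C4) to give lithium alkoxide 21, and on warming in THF/DMPU this alkoxide displaces the ortho fluoride by addition–elimination (forming O1–C8a). The closest known reaction types are the opening of terminal epoxides, styrene oxides included, by 2-aryl-2-lithio-1,3-dithianes and the base-mediated intramolecular SNAr of 3-(2-fluoroaryl)propan-1-olates to chromans and flavans; their merger into one annulation on a dithiane-masked acyl anion is the untested part. Ring C closes as a six-membered ring in the 6-exo-trig mode (Meisenheimer-type attack at C8a, the breaking C8a=C8 π bond lying outside the new ring), helped by the gem-disubstitution at the spiro dithiane carbon and by the two MOM-oxy groups at C5 and C7, which are meta to C8a and so withdraw inductively without donating to it by resonance. No new stereocenter arises: C2 keeps the configuration of oxirane 10 because only the CH2–O bond is cleaved, and the spiro carbon C4 is not stereogenic. The step needs (a) deprotonation at the dithiane carbon and not on ring A, secured by the much higher acidity of the S,S-acetal C–H, by coordination of the neighboring MOM oxygen and by working at −78 °C, (b) attack at the oxirane CH2 and not at the benzylic carbon, secured by the bulk of the tertiary carbanion and the absence of Lewis acid, and (c) O-arylation at the only ring carbon that bears a leaving group.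

Step 9
Reactants: 22 (2S)-5,7-bis(methoxymethoxy)-2-[4-methoxy-3,5-bis(3-methylbut-2-en-1-yl)phenyl]-2,3-dihydrospiro[chromene-4,2'-[1,3]dithiane]; 13 water
Product: 23 (2S)-5,7-bis(methoxymethoxy)-2-[4-methoxy-3,5-bis(3-methylbut-2-en-1-yl)phenyl]-2,3-dihydro-4H-chromen-4-one
Conditions: MeI, CaCO3, MeCN/H2O 9:1, 45 °C
Reagents that add atoms: water, O
Why: Alkylative dethioacetalization (S-methylation, ring opening to a thionium ion stabilized by the ortho and para oxygens of ring A, hydrolysis) should free the C4 ketone, while the CaCO3 buffer keeps the MOM ethers, the prenyl olefins and C2 untouched.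

Step 10
Reactants: 23 (2S)-5,7-bis(methoxymethoxy)-2-[4-methoxy-3,5-bis(3-methylbut-2-en-1-yl)phenyl]-2,3-dihydro-4H-chromen-4-one
Product: 24 (2S)-5,7-dihydroxy-2-[4-methoxy-3,5-bis(3-methylbut-2-en-1-yl)phenyl]-2,3-dihydro-4H-chromen-4-one
Conditions: HCl (3 M aq.), MeOH, 40 °C
Reagents that add atoms: none
Why: Acid-catalyzed acetal exchange with methanol (MOM cleavage) frees the C5 and C7 phenols, the aryl methyl ether and the prenyl groups (which have no neighboring free phenol to cyclize onto) should survive dilute acid, and an acidic rather than basic medium avoids retro-oxa-Michael ring opening and racemization at C2.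

**Compound list**

1 | methyl 3,5-dibromo-4-hydroxybenzoate | COC(=O)c1cc(Br)c(O)c(Br)c1 | starting material
2 | iodomethane | CI | starting material
3 | methyl 3,5-dibromo-4-methoxybenzoate | COC(=O)c1cc(Br)c(OC)c(Br)c1 | intermediate
4 | tributyl(3-methylbut-2-en-1-yl)stannane | CCCC[Sn](CCCC)(CCCC)CC=C(C)C | starting material
5 | methyl 4-methoxy-3,5-bis(3-methylbut-2-en-1-yl)benzoate | COC(=O)c1cc(CC=C(C)C)c(OC)c(CC=C(C)C)c1 | intermediate
6 | chloroiodomethane | ClCI | starting material
7 | lithium 2-chloro-1-methoxy-1-[4-methoxy-3,5-bis(3-methylbut-2-en-1-yl)phenyl]ethan-1-olate (racemic hemiketal adduct) | COC(O[Li])(CCl)c1cc(CC=C(C)C)c(OC)c(CC=C(C)C)c1 | intermediate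
8 | 2-chloro-1-[4-methoxy-3,5-bis(3-methylbut-2-en-1-yl)phenyl]ethan-1-one | COc1c(CC=C(C)C)cc(C(=O)CCl)cc1CC=C(C)C | intermediate
9 | (1R)-2-chloro-1-[4-methoxy-3,5-bis(3-methylbut-2-en-1-yl)phenyl]ethan-1-ol | COc1c(CC=C(C)C)cc([C@@H](O)CCl)cc1CC=C(C)C | intermediate
10 | (2R)-2-[4-methoxy-3,5-bis(3-methylbut-2-en-1-yl)phenyl]oxirane | COc1c(CC=C(C)C)cc([C@@H]2CO2)cc1CC=C(C)C | intermediate
11 | 5-fluorobenzene-1,3-diol (5-fluororesorcinol) | Oc1cc(O)cc(F)c1 | starting material
12 | N,N-dimethylformamide | CN(C)C=O | starting material
13 | water | O | starting material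
14 | N-[(2-fluoro-4,6-dihydroxyphenyl)methylidene]-N-methylmethanaminium chloride | C[N+](C)=Cc1c(O)cc(O)cc1F.[Cl-] | intermediate
15 | 2-fluoro-4,6-dihydroxybenzaldehyde | O=Cc1c(O)cc(O)cc1F | intermediate
16 | propane-1,3-dithiol | SCCCS | starting material
17 | 2-(2-fluoro-4,6-dihydroxyphenyl)-1,3-dithiane | Oc1cc(O)c(C2SCCCS2)c(F)c1 | intermediate
18 | chloromethyl methyl ether | COCCl | starting material
19 | 2-[2-fluoro-4,6-bis(methoxymethoxy)phenyl]-1,3-dithiane | COCOc1cc(OCOC)c(C2SCCCS2)c(F)c1 | intermediate
20 | 2-[2-fluoro-4,6-bis(methoxymethoxy)phenyl]-2-lithio-1,3-dithiane | [Li]C1(SCCCS1)c1c(F)cc(OCOC)cc1OCOC | intermediate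
21 | lithium (1S)-2-{2-[2-fluoro-4,6-bis(methoxymethoxy)phenyl]-1,3-dithian-2-yl}-1-[4-methoxy-3,5-bis(3-methylbut-2-en-1-yl)phenyl]ethan-1-olate | COc1c(CC=C(C)C)cc([C@@H](O[Li])CC2(SCCCS2)c2c(F)cc(OCOC)cc2OCOC)cc1CC=C(C)C | intermediate
22 | (2S)-5,7-bis(methoxymethoxy)-2-[4-methoxy-3,5-bis(3-methylbut-2-en-1-yl)phenyl]-2,3-dihydrospiro[chromene-4,2'-[1,3]dithiane] | COc1c(CC=C(C)C)cc([C@@H]2CC3(SCCCS3)c3c(OCOC)cc(OCOC)cc3O2)cc1CC=C(C)C | intermediate
23 | (2S)-5,7-bis(methoxymethoxy)-2-[4-methoxy-3,5-bis(3-methylbut-2-en-1-yl)phenyl]-2,3-dihydro-4H-chromen-4-one | COc1c(CC=C(C)C)cc([C@@H]2CC(=O)c3c(OCOC)cc(OCOC)cc3O2)cc1CC=C(C)C | intermediate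
24 | (2S)-5,7-dihydroxy-2-[4-methoxy-3,5-bis(3-methylbut-2-en-1-yl)phenyl]-2,3-dihydro-4H-chromen-4-one | COc1c(CC=C(C)C)cc([C@@H]2CC(=O)c3c(O)cc(O)cc3O2)cc1CC=C(C)C | target

**Step count and risks**

Total steps: 10. Longest linear sequence: 7 steps (steps 1, 2, 3, 4, 8, 9, 10); the ring A branch (steps 5, 6, 7) joins at step 8.

Steps most likely to fail:

Step 8 (proposed new method). Three processes may interfere: metalation of ring A next to fluorine with later loss of LiF, attack of the carbanion at the benzylic oxirane carbon, and failure of the lithium alkoxide to displace fluoride from the electron-rich ring before it decomposes. The fallback uses known chemistry and separates the two bond formations. It sets out from 19 and 10: the lithiated dithiane opens the oxirane in THF/DMPU between −78 and 0 °C and the mixture is quenched with aqueous NH4Cl, so that the alcohol (1S)-2-{2-[2-fluoro-4,6-bis(methoxymethoxy)phenyl]-1,3-dithian-2-yl}-1-[4-methoxy-3,5-bis(3-methylbut-2-en-1-yl)phenyl]ethan-1-ol F1 is isolated and purified. F1 is then cyclized in a separate operation as its potassium alkoxide (KOt-Bu, DMSO, 60 °C), the established fluoride-displacement closure of flavans, and this returns to the route at 22.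

Step 2. Allylic transposition at palladium may give 1,1-dimethylallyl (reverse prenyl) groups, and the second coupling next to the first prenyl group may stall. The fallback builds each prenyl group in two stages, with no regiochemical ambiguity in the C–C coupling. It sets out from 3: Stille coupling with allyltributylstannane (Pd(PPh3)4, DMF, 100 °C) should give methyl 4-methoxy-3,5-di(prop-2-en-1-yl)benzoate F2. Double olefin cross-metathesis of F2 with excess 2-methylbut-2-ene (second-generation Grubbs catalyst, RuCl2(=CHPh)(PCy3)(H2IMes), CH2Cl2, 40 °C) then converts both allyl groups into prenyl groups and returns to the route at 5.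

Step 3. The hemiketal adduct may collapse before the quench and take up a second carbenoid, or chloromethyllithium may decompose by α-elimination before it adds to the electron-rich ester. The fallback avoids the chloromethyl ketone and replaces steps 3 and 4, at the cost of half the material. It sets out from 5: LiAlH4 reduction (THF, 0 °C) gives [4-methoxy-3,5-bis(3-methylbut-2-en-1-yl)phenyl]methanol F3, and MnO2 oxidation (CH2Cl2, rt) gives 4-methoxy-3,5-bis(3-methylbut-2-en-1-yl)benzaldehyde F4. Corey–Chaykovsky methylenation (Me3S+ I−, NaH, DMSO/THF) gives racemic 2-[4-methoxy-3,5-bis(3-methylbut-2-en-1-yl)phenyl]oxirane F5. Jacobsen hydrolytic kinetic resolution with the enantiomer of the (salen)Co(OAc) complex that hydrolyses the (S)-oxirane (0.55 equiv H2O, THF, rt) leaves the (R)-oxirane and converts its antipode into (1S)-1-[4-methoxy-3,5-bis(3-methylbut-2-en-1-yl)phenyl]ethane-1,2-diol F6, which is separated; the route is rejoined at 10.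

**Further compounds**

F1 | step 8 | (1S)-2-{2-[2-fluoro-4,6-bis(methoxymethoxy)phenyl]-1,3-dithian-2-yl}-1-[4-methoxy-3,5-bis(3-methylbut-2-en-1-yl)phenyl]ethan-1-ol | COc1c(CC=C(C)C)cc([C@@H](O)CC2(SCCCS2)c2c(F)cc(OCOC)cc2OCOC)cc1CC=C(C)C
F2 | step 2 | methyl 4-methoxy-3,5-di(prop-2-en-1-yl)benzoate | COC(=O)c1cc(CC=C)c(OC)c(CC=C)c1
F3 | step 3 | [4-methoxy-3,5-bis(3-methylbut-2-en-1-yl)phenyl]methanol | COc1c(CC=C(C)C)cc(CO)cc1CC=C(C)C
F4 | step 3 | 4-methoxy-3,5-bis(3-methylbut-2-en-1-yl)benzaldehyde | COc1c(CC=C(C)C)cc(C=O)cc1CC=C(C)C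
F5 | step 3 | racemic 2-[4-methoxy-3,5-bis(3-methylbut-2-en-1-yl)phenyl]oxirane | COc1c(CC=C(C)C)cc(C2CO2)cc1CC=C(C)C
F6 | step 3 | (1S)-1-[4-methoxy-3,5-bis(3-methylbut-2-en-1-yl)phenyl]ethane-1,2-diol | COc1c(CC=C(C)C)cc([C@H](O)CO)cc1CC=C(C)C
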